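**Strategy.** Both ester C6–O bonds are disconnected. A double Mitsunobu inversion joins two molecules of 6-epi-incarvilline to silyl-protected 4,4′-dihydroxy-α-truxillic acid, the solid-state photodimer of p-coumaric acid. The amino alcohol rests on one step, a 5-exo radical cyclisation of a chloromethyl ketone onto a 5-methyl-1,2,3,6-tetrahydropyridine. It forms C5–C4a, closes the cyclopentanone as the last ring, and sets C4a (cis fusion) and C4 (hydrogen delivered to the convex face). It exploits the C6 carbonyl next to C5H2, the cis C4a–C7a ring fusion and the methyl-bearing C4 of the piperidine ring. The single stereocentre C7a, from a rhodium-catalysed vinyl addition, controls all others.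

Key step: step 8

Remark: atom labels follow the octahydrocyclopenta[c]pyridine numbering of each amino-alcohol half (C1, N2, C3, C4, C4a, C5, C6, C7, C7a). The two halves are identical, so the alcohol 16 is made once and used twice; likewise two molecules of 1 are consumed per molecule of 2.

Step 1
Reactants: 1 (E)-3-(4-hydroxyphenyl)prop-2-enoic acid (p-coumaric acid) (2 equiv; two molecules of 1 combine head-to-tail)
Product: 2 (1α,2α,3β,4β)-2,4-bis(4-hydroxyphenyl)cyclobutane-1,3-dicarboxylic acid (4,4′-dihydroxy-α-truxillic acid)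
Conditions: hν (medium-pressure Hg lamp, Pyrex filter), finely ground crystals suspended in hexane, rt
Reagents that add atoms: second molecule of 1, (E)-3-(4-hydroxyphenyl)prop-2-enoic acid OC(=O)/C=C/c1ccc(O)cc1
Why: In the crystal two molecules of the E-acid pack head-to-tail with parallel double bonds within reach, so the topochemical [2+2] photodimerisation should join them into the centrosymmetric α-truxillic acid, all four cyclobutane stereocentres being fixed by the lattice and the E geometry.

Step 2
Reactants: 2 4,4′-dihydroxy-α-truxillic acid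
Product: 4 (1α,2α,3β,4β)-2,4-bis[4-(tert-butyldimethylsilyloxy)phenyl]cyclobutane-1,3-dicarboxylic acid, via tetrasilylated intermediate 3 (not isolated)
Conditions: TBSCl (5 equiv), imidazole (10 equiv), DMF, rt; then AcOH/THF/H2O (3:1:1), rt
Reagents that add atoms: tert-butyldimethylsilyl chloride CC(C)(C)[Si](C)(C)Cl
Why: The silyl chloride with imidazole silylates phenols and acids alike, and the labile silyl esters are then hydrolysed by aqueous acetic acid while the aryl silyl ethers stay (standard protection, no stereocentre touched).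

Step 3
Reactants: 5 methyl (2E)-4-bromobut-2-enoate; 6 2-methylprop-2-en-1-amine
Product: 8 methyl (2E)-4-[(tert-butoxycarbonyl)(2-methylprop-2-en-1-yl)amino]but-2-enoate, via secondary amine 7 (not isolated)
Conditions: 6 (4 equiv), THF, 0 °C; filter, evaporate excess 6; then Boc2O, CH2Cl2, rt
Reagents that add atoms: di-tert-butyl dicarbonate CC(C)(C)OC(=O)OC(=O)OC(C)(C)C
Why: SN2 displacement of the allylic bromide by the primary amine (used in excess to suppress double alkylation) is followed by carbamate formation, which also removes the nucleophilicity of nitrogen for the later steps.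

Step 4
Reactants: 8 methyl (2E)-4-[(tert-butoxycarbonyl)(2-methylprop-2-en-1-yl)amino]but-2-enoate
Product: 9 methyl (3S)-3-({(tert-butoxycarbonyl)(2-methylprop-2-en-1-yl)amino}methyl)pent-4-enoate
Conditions: CH2=CHBF3K (3 equiv), [Rh(cod)2]BF4 (3 mol %), (R)-BINAP (3.3 mol %), Et3N (2 equiv), toluene/H2O (10:1), 100 °C
Reagents that add atoms: potassium vinyltrifluoroborate C=C[B-](F)(F)F.[K+]
Why: Rhodium-catalysed asymmetric 1,4-addition of an alkenylboron reagent (Hayashi–Miyaura reaction) to the E-enoate, in which the (R)-BINAP complex should deliver the vinyl group to the α-Re face and so set the future C7a as (S) in 9.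

Step 5
Reactants: 9 methyl (3S)-3-({(tert-butoxycarbonyl)(2-methylprop-2-en-1-yl)amino}methyl)pent-4-enoate
Product: 10 tert-butyl (3S)-3-(2-methoxy-2-oxoethyl)-5-methyl-3,6-dihydropyridine-1(2H)-carboxylate
Conditions: second-generation Grubbs catalyst RuCl2(=CHPh)(H2IMes)(PCy3) (5 mol %), CH2Cl2 (0.01 M), 40 °C
Reagents that add atoms: none
Why: Ring-closing metathesis of the vinyl and methallyl groups, driven by loss of ethene, closes the piperidine ring as a 1,2,3,6-tetrahydropyridine with the trisubstituted C4a=C4 double bond and leaves the stereocentre untouched.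

Step 6
Reactants: 10 tert-butyl (3S)-3-(2-methoxy-2-oxoethyl)-5-methyl-3,6-dihydropyridine-1(2H)-carboxylate
Product: 11 tert-butyl (3R)-3-(1-methoxy-1-oxopropan-2-yl)-5-methyl-3,6-dihydropyridine-1(2H)-carboxylate (both epimers at the new centre)
Conditions: LiN(i-Pr)2 (LDA), THF, −78 °C; then MeI, −78 to 0 °C
Reagents that add atoms: iodomethane CI
Why: Alkylation of the lithium ester enolate with iodomethane introduces the C7 methyl group, and the new stereocentre is left uncontrolled because it later sits α to the ketone and is equilibrated in step 8.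

Step 7
Reactants: 11 tert-butyl (3R)-3-(1-methoxy-1-oxopropan-2-yl)-5-methyl-3,6-dihydropyridine-1(2H)-carboxylate
Product: 12 tert-butyl (3R)-3-(4-chloro-3-oxobutan-2-yl)-5-methyl-3,6-dihydropyridine-1(2H)-carboxylate (both epimers at C2 of the side chain)
Conditions: ICH2Cl (1.5 equiv), MeLi·LiBr (1.4 equiv), THF, −78 °C; AcOH quench at −78 °C
Reagents that add atoms: chloroiodomethane ClCI
Why: Chloromethyllithium, formed by iodine–lithium exchange in the presence of the ester, adds once to give a tetrahedral intermediate that is stable at −78 °C and collapses to the chloromethyl ketone on acidic quench (halomethyllithium acylation of esters).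

Step 8
Reactants: 12 tert-butyl (3R)-3-(4-chloro-3-oxobutan-2-yl)-5-methyl-3,6-dihydropyridine-1(2H)-carboxylate
Product: 14 tert-butyl (4R,4aS,7S,7aR)-4,7-dimethyl-6-oxooctahydro-2H-cyclopenta[c]pyridine-2-carboxylate, via C7-epimer mixture 13 (not isolated)
Conditions: Bu3SnH (1.2 equiv) and AIBN (0.1 equiv) added over 6 h by syringe pump, benzene (0.005 M), reflux; evaporate; then NaOMe (0.2 equiv), MeOH, rt
Reagents that add atoms: none
Why: The tributylstannyl radical abstracts chlorine from 12 to give the α-keto radical at C5, which adds to C4a of the ring alkene, and the resulting tertiary C4 radical takes hydrogen from the stannane; the closest known reaction type is the tin-hydride-mediated cyclisation of α-halo ketones onto cycloalkenes. The cyclopentanone ring (C5, C6, C7, C7a, C4a) closes in the 5-exo-trig mode, since attack at the methyl-bearing C4 would give a bridged six-membered ring and a less stabilised secondary radical. C4a is controlled by the C7a stereocentre, because the three-atom tether can reach only the alkene face on which it stands, so the ring fusion must be cis. C4 is controlled by the new ring: strain with the C4 methyl should hold the C4a–C5 bond pseudo-axial over one lobe of the radical, so the stannane delivers hydrogen to the open convex face, cis to H4a. C7, now α to the ketone, is equilibrated by methoxide and should settle as the exo-methyl epimer, trans to the C7a–C1 bond. The step needs cyclisation to outrun direct reduction of the α-keto radical, which the low stannane concentration and the polarity match between the electrophilic radical and the electron-rich trisubstituted alkene should secure.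

Step 9
Reactants: 14 tert-butyl (4R,4aS,7S,7aR)-4,7-dimethyl-6-oxooctahydro-2H-cyclopenta[c]pyridine-2-carboxylate
Product: 16 (4R,4aS,6S,7S,7aR)-2,4,7-trimethyloctahydro-1H-cyclopenta[c]pyridin-6-ol (6-epi-incarvilline), via carbamate alcohol 15 (not isolated)
Conditions: LiAlH4 (5 equiv), THF, 0 °C for 1 h, then reflux; aqueous NaOH work-up
Reagents that add atoms: none
Why: Hydride should attack the C6 carbonyl from the convex face of the cis-fused bicycle (the face of H4a and H7a), giving the 6S alcohol with hydroxyl trans to the C7 methyl, and at reflux LiAlH4 reduces the tert-butyl carbamate to the N-methyl group.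

Step 10
Reactants: 16 6-epi-incarvilline (2.2 equiv; two molecules are incorporated); 4 bis-silylated α-truxillic diacid
Product: 17 bis[(4R,4aS,6R,7S,7aR)-2,4,7-trimethyloctahydro-1H-cyclopenta[c]pyridin-6-yl] (1α,2α,3β,4β)-2,4-bis[4-(tert-butyldimethylsilyloxy)phenyl]cyclobutane-1,3-dicarboxylate
Conditions: PPh3 (3 equiv), DIAD (3 equiv), THF, 0 °C to rt
Reagents that add atoms: none
Why: Mitsunobu esterification, in which each carboxylate displaces the oxyphosphonium group by SN2 with inversion, converts both 6S alcohols into the 6R esters of the target.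

Step 11
Reactants: 17 bis-silyl ether of the target
Product: 18 bis[(4R,4aS,6R,7S,7aR)-2,4,7-trimethyloctahydro-1H-cyclopenta[c]pyridin-6-yl] (1α,2α,3β,4β)-2,4-bis(4-hydroxyphenyl)cyclobutane-1,3-dicarboxylate (CNP0180864.2)
Conditions: HF·pyridine, THF, 0 °C to rt; aqueous NaHCO3 work-up
Reagents that add atoms: none
Why: Fluoride cleaves the two aryl silyl ethers under conditions that should leave the hindered esters, the cyclobutane stereocentres and the tertiary amines untouched.

**Compound list**

1 | (E)-3-(4-hydroxyphenyl)prop-2-enoic acid (p-coumaric acid) | OC(=O)/C=C/c1ccc(O)cc1 | starting material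
2 | (1α,2α,3β,4β)-2,4-bis(4-hydroxyphenyl)cyclobutane-1,3-dicarboxylic acid (4,4′-dihydroxy-α-truxillic acid, centrosymmetric) | OC(=O)[C@H]1[C@H](c2ccc(O)cc2)[C@H](C(=O)O)[C@H]1c1ccc(O)cc1 | intermediate
3 | bis(tert-butyldimethylsilyl) ester of 4 (tetrasilylated α-truxillate, not isolated) | CC(C)(C)[Si](C)(C)OC(=O)[C@H]1[C@H](c2ccc(O[Si](C)(C)C(C)(C)C)cc2)[C@H](C(=O)O[Si](C)(C)C(C)(C)C)[C@H]1c1ccc(O[Si](C)(C)C(C)(C)C)cc1 | intermediate
4 | (1α,2α,3β,4β)-2,4-bis[4-(tert-butyldimethylsilyloxy)phenyl]cyclobutane-1,3-dicarboxylic acid | OC(=O)[C@H]1[C@H](c2ccc(O[Si](C)(C)C(C)(C)C)cc2)[C@H](C(=O)O)[C@H]1c1ccc(O[Si](C)(C)C(C)(C)C)cc1 | intermediate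
5 | methyl (2E)-4-bromobut-2-enoate | COC(=O)/C=C/CBr | starting material
6 | 2-methylprop-2-en-1-amine | CC(=C)CN | starting material
7 | methyl (2E)-4-[(2-methylprop-2-en-1-yl)amino]but-2-enoate (not isolated) | COC(=O)/C=C/CNCC(C)=C | intermediate
8 | methyl (2E)-4-[(tert-butoxycarbonyl)(2-methylprop-2-en-1-yl)amino]but-2-enoate | COC(=O)/C=C/CN(CC(C)=C)C(=O)OC(C)(C)C | intermediate
9 | methyl (3S)-3-({(tert-butoxycarbonyl)(2-methylprop-2-en-1-yl)amino}methyl)pent-4-enoate | COC(=O)C[C@@H](C=C)CN(CC(C)=C)C(=O)OC(C)(C)C | intermediate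
10 | tert-butyl (3S)-3-(2-methoxy-2-oxoethyl)-5-methyl-3,6-dihydropyridine-1(2H)-carboxylate | COC(=O)C[C@@H]1CN(C(=O)OC(C)(C)C)CC(C)=C1 | intermediate
11 | tert-butyl (3R)-3-(1-methoxy-1-oxopropan-2-yl)-5-methyl-3,6-dihydropyridine-1(2H)-carboxylate, both epimers at C2 of the propanoate | COC(=O)C(C)[C@@H]1CN(C(=O)OC(C)(C)C)CC(C)=C1 | intermediate
12 | tert-butyl (3R)-3-(4-chloro-3-oxobutan-2-yl)-5-methyl-3,6-dihydropyridine-1(2H)-carboxylate, both epimers at C2 of the side chain | ClCC(=O)C(C)[C@@H]1CN(C(=O)OC(C)(C)C)CC(C)=C1 | intermediate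
13 | tert-butyl (4R,4aS,7aR)-4,7-dimethyl-6-oxooctahydro-2H-cyclopenta[c]pyridine-2-carboxylate, cis-fused, mixture of C7 epimers (not isolated) | CC1[C@@H]2CN(C(=O)OC(C)(C)C)C[C@H](C)[C@@H]2CC1=O | intermediate
14 | tert-butyl (4R,4aS,7S,7aR)-4,7-dimethyl-6-oxooctahydro-2H-cyclopenta[c]pyridine-2-carboxylate | C[C@H]1[C@@H]2CN(C(=O)OC(C)(C)C)C[C@H](C)[C@@H]2CC1=O | intermediate
15 | tert-butyl (4R,4aS,6S,7S,7aR)-6-hydroxy-4,7-dimethyloctahydro-2H-cyclopenta[c]pyridine-2-carboxylate (not isolated) | C[C@H]1[C@@H]2CN(C(=O)OC(C)(C)C)C[C@H](C)[C@@H]2C[C@@H]1O | intermediate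
16 | (4R,4aS,6S,7S,7aR)-2,4,7-trimethyloctahydro-1H-cyclopenta[c]pyridin-6-ol (6-epi-incarvilline) | C[C@H]1[C@@H]2CN(C)C[C@H](C)[C@@H]2C[C@@H]1O | intermediate
17 | bis[(4R,4aS,6R,7S,7aR)-2,4,7-trimethyloctahydro-1H-cyclopenta[c]pyridin-6-yl] (1α,2α,3β,4β)-2,4-bis[4-(tert-butyldimethylsilyloxy)phenyl]cyclobutane-1,3-dicarboxylate | C[C@H]1[C@@H]2CN(C)C[C@H](C)[C@@H]2C[C@H]1OC(=O)[C@H]1[C@H](c2ccc(O[Si](C)(C)C(C)(C)C)cc2)[C@H](C(=O)O[C@@H]2C[C@@H]3[C@@H](CN(C)C[C@@H]3C)[C@@H]2C)[C@H]1c1ccc(O[Si](C)(C)C(C)(C)C)cc1 | intermediate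
18 | bis[(4R,4aS,6R,7S,7aR)-2,4,7-trimethyloctahydro-1H-cyclopenta[c]pyridin-6-yl] (1α,2α,3β,4β)-2,4-bis(4-hydroxyphenyl)cyclobutane-1,3-dicarboxylate | C[C@H]1[C@@H]2CN(C)C[C@H](C)[C@@H]2C[C@H]1OC(=O)[C@H]1[C@H](c2ccc(O)cc2)[C@H](C(=O)O[C@@H]2C[C@@H]3[C@@H](CN(C)C[C@@H]3C)[C@@H]2C)[C@H]1c1ccc(O)cc1 | target

**Count and risks**

Total step count: 11. Longest linear sequence: 9 steps (steps 3 to 11, from 5 and 6 to 18).

Steps most likely to fail:

Step 8. The α-keto radical may be reduced by the stannane before it cyclises, or hydrogen may be delivered to both faces of the C4 radical. The fallback sets out from 12 and comes back at 13. It ends the radical chain by iodine transfer and sets C4 by hydrogenation instead. Halide exchange (NaI, acetone, rt) gives the iodomethyl ketone F1. Iodine-atom-transfer cyclisation without any hydrogen donor ((Bu3Sn)2 10 mol %, hν, benzene, 80 °C) gives the cis-fused tertiary iodide F2. DBU (toluene, 80 °C) removes HI to give the ene-carbamate F3, whose double-bond isomers converge in the next operation. Hydrogenation over palladium on carbon (H2, Pd/C, EtOAc) from the convex face returns 13, which is equilibrated to 14 with NaOMe as in step 8.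

Step 4. Protodeboronation or oligomerisation of the vinylboron reagent may outrun the slow addition to the enoate, or the facial selectivity may be low. The fallback sets out from 8 and comes back at 9 by an iridium-catalysed allylic alkylation. Reduction with i-Bu2AlH (CH2Cl2, −78 °C) gives the allylic alcohol F4, and ClCO2Me with pyridine gives the methyl carbonate F5. Branched-selective asymmetric allylic alkylation ([Ir(cod)Cl]2, binaphthol-derived bis(1-phenylethyl)phosphoramidite ligand in the enantiomer that gives the 2R product, dimethyl malonate, THF, rt) gives the branched malonate F6. Krapcho demethoxycarbonylation (LiCl, DMSO/H2O, 130 °C) returns 9.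

Step 10. The second esterification may stall at the hindered mono-ester, or the activated alcohol may eliminate. The fallback sets out from 16 and 4 and comes back at 17. It replaces the redox condensation by an SN2 reaction of a carboxylate salt with a sulfonate. MsCl and Et3N (CH2Cl2, 0 °C) convert 16 into the mesylate F7. Cs2CO3 in DMF converts 4 into the dicaesium salt F8. Heating F8 with F7 (2.2 equiv, DMF, 60 °C) should give 17 with inversion at both C6 centres.

Further compounds
F1 | step 8 | tert-butyl (3R)-3-(4-iodo-3-oxobutan-2-yl)-5-methyl-3,6-dihydropyridine-1(2H)-carboxylate, both epimers at C2 of the side chain | ICC(=O)C(C)[C@@H]1CN(C(=O)OC(C)(C)C)CC(C)=C1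
F2 | step 8 | tert-butyl (4aR,7aS)-4-iodo-4,7-dimethyl-6-oxooctahydro-2H-cyclopenta[c]pyridine-2-carboxylate, cis-fused with C4a and C7a arranged as in 13, mixture at C4 and C7 | CC1[C@@H]2CN(C(=O)OC(C)(C)C)CC(C)(I)[C@@H]2CC1=O
F3 | step 8 | tert-butyl (4aR,7aR)-4,7-dimethyl-6-oxo-1,4a,5,6,7,7a-hexahydro-2H-cyclopenta[c]pyridine-2-carboxylate, cis-fused, mixture at C7 | CC1[C@@H]2CN(C(=O)OC(C)(C)C)C=C(C)[C@@H]2CC1=O
F4 | step 4 | tert-butyl [(2E)-4-hydroxybut-2-en-1-yl](2-methylprop-2-en-1-yl)carbamate | OC/C=C/CN(CC(C)=C)C(=O)OC(C)(C)C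
F5 | step 4 | tert-butyl {(2E)-4-[(methoxycarbonyl)oxy]but-2-en-1-yl}(2-methylprop-2-en-1-yl)carbamate | COC(=O)OC/C=C/CN(CC(C)=C)C(=O)OC(C)(C)C
F6 | step 4 | dimethyl 2-[(2R)-1-{(tert-butoxycarbonyl)(2-methylprop-2-en-1-yl)amino}but-3-en-2-yl]propanedioate | COC(=O)C(C(=O)OC)[C@@H](C=C)CN(CC(C)=C)C(=O)OC(C)(C)C
F7 | step 10 | (4R,4aS,6S,7S,7aR)-2,4,7-trimethyloctahydro-1H-cyclopenta[c]pyridin-6-yl methanesulfonate | C[C@H]1[C@@H]2CN(C)C[C@H](C)[C@@H]2C[C@@H]1OS(C)(=O)=O
F8 | step 10 | dicaesium (1α,2α,3β,4β)-2,4-bis[4-(tert-butyldimethylsilyloxy)phenyl]cyclobutane-1,3-dicarboxylate | [Cs+].[Cs+].[O-]C(=O)[C@H]1[C@H](c2ccc(O[Si](C)(C)C(C)(C)C)cc2)[C@H](C([O-])=O)[C@H]1c1ccc(O[Si](C)(C)C(C)(C)C)cc1
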